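Readings and results were computed on assumed constants; scatter was added.

Late in the east run, X has fallen to 0.4 % of the charge by 2.50 min, yet D keeps dropping, from 90.1 % there to 45.3 % at 10.0 min. So in these flasks, where catalyst Q turns X into D, D is also lost.

all flasks: X 0.11 M

| run | Q | temperature | remark | time |
|---|---|---|---|---|
| south-west | 0.067 mM | −30 °C | run made earlier |  |
| east | 0.15 mM | −8 °C | run made earlier |  |
| teal | 0.10 mM | 0 °C |  | 8.0 min |
| ochre | 0.10 mM | −20 °C |  | 8.0 min |
| amber | 0.10 mM | −40 °C |  | 8.0 min |

| run | time / min | D / % | X / % |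
|---|---|---|---|
| south-west | 4.00 | 12.1 | 87.5 |
| south-west | 6.00 | 17.3 | 81.6 |
| south-west | 8.00 | 24.9 | 77.6 |
| south-west | 12.0 | 34.4 | 64.6 |
| south-west | 20.0 | 57.6 | 43.1 |
| south-west | 25.0 | 72.5 | 27.1 |
| south-west | 40.0 | 95.8 | 2.7 |
| east | 0.833 | 53.5 | 46.2 |
| east | 1.33 | 80.1 | 18.5 |
| east | 2.00 | 93.7 | 1.1 |
| east | 2.50 | 90.1 | 0.4 |
| east | 4.00 | 77.7 | 0 |
| east | 6.00 | 63.7 | 0 |
| east | 10.0 | 45.3 | 0.1 |

(each reading ± 1 percentage point)



* the flask with the highest amount of D, in percent of the X charged ("all alike" if they lie within 1.5 percentage points) (teal / ochre / amber / all alike)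
* final D, as a percentage of the X charged, in teal
* final D, as a percentage of the X charged, in ochre
* final D, as a percentage of the X charged, in amber

How fast does D go? On a logarithmic scale, the east readings from 2.50 min on lie close to a straight line, a pseudo-first-order loss. Read from 2.50 min to 10.0 min, with X at 0.4 % or less, they give 0.0398 min⁻¹ for the decades of D lost per minute, the decade rate. The line predicts 78.5 % at 4.00 min, against a reading of 77.7 %, and it meets the full charge at 1.36 min.

What is the decade rate in teal? I assume it scales with [Q], which gives a factor of 0.667. The temperature step is harder. X turnover per unit of Q rose 8.38-fold from −30 °C to −8 °C, but the loss of D has been seen at one temperature. I therefore take half of the logarithmic step for the warming to 0 °C, a factor of 1.47. My estimate for teal is then 0.0391 min⁻¹. Keeping the east starting point, I reckon D in teal at 55.1 %.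

Which flask leads? The same turnover scaling gives about 93.2 % converted in ochre and 13.5 % in amber. So I expect ochre to hold more D than the other flasks.

The forecast chose ochre, with 35 % for teal, lower than my figure and called “the least certain value”, 91 % for ochre and 10.9 % for amber.

The flasks give ochre as the highest, with 49.3 % in teal, 90.9 % in ochre and 10.7 % in amber.

    X + Q → L (k = 273 L mol⁻¹ s⁻¹, Ea = 39.0 kJ mol⁻¹)
    L → Q + D (k = 2.72 s⁻¹, Ea = 58.0 kJ mol⁻¹)
    Q + D → Q + E (k = 4.22 L mol⁻¹ s⁻¹, Ea = 40.0 kJ mol⁻¹)
    (constants at −20 °C)

Teal falls from 74.1 % at 4.00 min to 49.3 % at 8.00 min, a decade rate of 0.0442 min⁻¹, faster than my 0.0391 min⁻¹. Its line meets the full charge at 1.05 min. The neighbouring flask is teal with 1.7 × 10⁻⁴ M of Q, so [Q] is 1.70 times as high. Multiplying the decade rate by that ratio and dividing the starting time by it gives 27.9 % of D at 8.00 min. That flask holds 27.9 %.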